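**Retrosynthetic overview**
1. Target 13 ⇐ macrocyclic tetramethyl ether 12 by global O-demethylation.
2. 12 ⇐ seco chloride/phenol 11 by closing the 17-membered ring at the hindered ring C–O–ring D diaryl ether C–O bond (palladium; key step).
3. 11 ⇐ bisphenol 5 + bromo/chloro bibenzyl 10 through the ring A–O–ring B diaryl ether C–O bond (copper); Br is addressed by copper, Cl is kept for palladium.
4. 5 ⇐ 1 + 2 and 10 ⇐ 6 + 7: each ethano bridge by Wittig olefination, then C=C reduction.
5. Ring order: the four benzene rings are bought; the only ring formed is the macrocycle, in step 6.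

Assumption: the SMILES has no stereocentre, no stereogenic double bond and no configurationally stable chirality element, so the target is achiral and no stereocontrol is needed.

Ring labels: ring A = trioxygenated ring from 6; ring B = para-phenylene from 2; ring C = 2,3,4-trioxygenated ring from 1; ring D = ortho-phenylene from 7.

**Route**

Step 1
Reactants: 1 2-hydroxy-3,4-dimethoxybenzaldehyde; 2 (4-benzyloxybenzyl)triphenylphosphonium chloride
Product: 4 6-[2-(4-benzyloxyphenyl)ethenyl]-2,3-dimethoxyphenol (E/Z mixture), via [4-(benzyloxy)benzylidene]triphenylphosphorane 3 (not isolated)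
Conditions: 2 (1.3 equiv), KOtBu (2.5 equiv), THF, 0 °C; then 1, rt to 50 °C
Reagents that add atoms: none
Why: Wittig olefination, in which the semi-stabilised benzylic ylide still condenses with the aldehyde although the extra base converts the ortho-hydroxyl into its phenoxide; the E/Z mixture is irrelevant because the alkene is saturated in step 2, and no stereocentre is formed.

Step 2
Reactants: 4 6-[2-(4-benzyloxyphenyl)ethenyl]-2,3-dimethoxyphenol
Product: 5 6-[2-(4-hydroxyphenyl)ethyl]-2,3-dimethoxyphenol
Conditions: H2 (1 atm), 10% Pd/C, EtOAc/MeOH, rt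
Reagents that add atoms: none
Why: Catalytic hydrogenation with concurrent hydrogenolysis, so Pd/C saturates the stilbene C=C and cleaves the benzyl ether in one operation while aryl methyl ethers are inert.

Step 3
Reactants: 6 3-bromo-4,5-dimethoxybenzaldehyde; 7 (2-chlorobenzyl)triphenylphosphonium chloride
Product: 9 1-bromo-5-[2-(2-chlorophenyl)ethenyl]-2,3-dimethoxybenzene (E/Z mixture), via (2-chlorobenzylidene)triphenylphosphorane 8 (not isolated)
Conditions: 7 (1.1 equiv), KOtBu (1.15 equiv), THF, 0 °C; then 6, rt
Reagents that add atoms: none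
Why: Wittig olefination of a non-enolisable aryl aldehyde; the aryl bromide and aryl chloride are inert to the ylide and both alkene isomers converge in step 4.

Step 4
Reactants: 9 1-bromo-5-[2-(2-chlorophenyl)ethenyl]-2,3-dimethoxybenzene
Product: 10 1-bromo-5-[2-(2-chlorophenyl)ethyl]-2,3-dimethoxybenzene
Conditions: p-toluenesulfonyl hydrazide (5 equiv), NaOAc (5 equiv), THF/H2O 1:1, reflux
Reagents that add atoms: none
Why: Diimide reduction, in which diimide from base-induced fragmentation of the sulfonyl hydrazide delivers two hydrogens to the C=C through a cyclic transition state and cannot cleave C–Br or C–Cl, which hydrogenation over palladium would endanger.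

Step 5
Reactants: 5 6-[2-(4-hydroxyphenyl)ethyl]-2,3-dimethoxyphenol; 10 1-bromo-5-[2-(2-chlorophenyl)ethyl]-2,3-dimethoxybenzene
Product: 11 6-[2-(4-{5-[2-(2-chlorophenyl)ethyl]-2,3-dimethoxyphenoxy}phenyl)ethyl]-2,3-dimethoxyphenol
Conditions: 5 (1.3 equiv), CuI (10 mol %), N,N-dimethylglycine hydrochloride (30 mol %), Cs2CO3 (2.5 equiv), 1,4-dioxane, 105 °C
Reagents that add atoms: none
Why: Ullmann-type diaryl ether coupling on amino-acid-ligated monovalent copper, which activates only the aryl bromide of 10 (the aryl chloride is inert at this temperature), while the unhindered ring B phenoxide of 5 couples much faster than the ring C phenoxide flanked by an alkyl and a methoxy group.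

Step 6
Reactants: 11 6-[2-(4-{5-[2-(2-chlorophenyl)ethyl]-2,3-dimethoxyphenoxy}phenyl)ethyl]-2,3-dimethoxyphenol
Product: 12 tetra-O-methyl ether of the target (the macrocycle with OMe at all four hydroxyl positions)
Conditions: Pd(OAc)2 (10 mol %), Me4tBuXPhos (2-di-tert-butylphosphino-3,4,5,6-tetramethyl-2',4',6'-triisopropylbiphenyl, 15 mol %), K3PO4 (3 equiv), toluene, 100 °C; 11 added over 12 h by syringe pump, final 2 mM
Reagents that add atoms: none
Why: Proposed new method: a palladium-catalysed macro-etherification (intramolecular Buchwald–Hartwig-type C–O coupling), to my knowledge not yet shown for closing a cyclophane through a tri-ortho-substituted diaryl ether from an unactivated aryl chloride; zerovalent palladium bearing one bulky biaryl di-tert-butylphosphine adds oxidatively to the ring D C–Cl bond left untouched by copper in step 5, the tethered potassium phenoxide of ring C displaces chloride on divalent palladium, and ligand bulk plus the ortho substituents on both aryl partners drive C–O reductive elimination, which is unimolecular so that slow addition disfavours oligomers; the closest known reactions are the intermolecular palladium-catalysed diaryl ether synthesis from aryl chlorides and ortho-substituted phenols with this ligand class and palladium-catalysed C–N macrocyclisations.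

Step 7
Reactants: 12 tetra-O-methyl ether of the target
Product: 13 target bis-catechol macrocycle (CNP0114693.0)
Conditions: BBr3 (8 equiv), CH2Cl2, −78 °C to rt; then H2O/MeOH, work-up under argon
Reagents that add atoms: none
Why: Lewis-acid O-demethylation, in which BBr3 coordinates each methoxy oxygen and bromide removes the methyl group by SN2 attack; the diaryl ether C–O bonds are not cleaved, and aqueous work-up hydrolyses the aryl borates to the two catechols.

**Compound list**
1 | 2-hydroxy-3,4-dimethoxybenzaldehyde | O=Cc1ccc(OC)c(OC)c1O | starting material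
2 | (4-benzyloxybenzyl)triphenylphosphonium chloride | [Cl-].C(c1ccc(OCc2ccccc2)cc1)[P+](c1ccccc1)(c1ccccc1)c1ccccc1 | starting material
3 | [4-(benzyloxy)benzylidene]triphenylphosphorane | C(c1ccc(OCc2ccccc2)cc1)=P(c1ccccc1)(c1ccccc1)c1ccccc1 | intermediate
4 | 6-[2-(4-benzyloxyphenyl)ethenyl]-2,3-dimethoxyphenol (E/Z mixture, geometry not defined) | COc1ccc(C=Cc2ccc(OCc3ccccc3)cc2)c(O)c1OC | intermediate
5 | 6-[2-(4-hydroxyphenyl)ethyl]-2,3-dimethoxyphenol | COc1ccc(CCc2ccc(O)cc2)c(O)c1OC | intermediate
6 | 3-bromo-4,5-dimethoxybenzaldehyde | COc1cc(C=O)cc(Br)c1OC | starting material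
7 | (2-chlorobenzyl)triphenylphosphonium chloride | [Cl-].Clc1ccccc1C[P+](c1ccccc1)(c1ccccc1)c1ccccc1 | starting material
8 | (2-chlorobenzylidene)triphenylphosphorane | Clc1ccccc1C=P(c1ccccc1)(c1ccccc1)c1ccccc1 | intermediate
9 | 1-bromo-5-[2-(2-chlorophenyl)ethenyl]-2,3-dimethoxybenzene (E/Z mixture, geometry not defined) | COc1cc(C=Cc2ccccc2Cl)cc(Br)c1OC | intermediate
10 | 1-bromo-5-[2-(2-chlorophenyl)ethyl]-2,3-dimethoxybenzene | COc1cc(CCc2ccccc2Cl)cc(Br)c1OC | intermediate
11 | 6-[2-(4-{5-[2-(2-chlorophenyl)ethyl]-2,3-dimethoxyphenoxy}phenyl)ethyl]-2,3-dimethoxyphenol | COc1cc(CCc2ccccc2Cl)cc(Oc2ccc(CCc3ccc(OC)c(OC)c3O)cc2)c1OC | intermediate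
12 | tetra-O-methyl ether of the target macrocycle (achiral) | COc1cc2cc(c1OC)Oc1ccc(cc1)CCc1ccc(OC)c(OC)c1Oc1ccccc1CC2 | intermediate
13 | target macrocyclic bis(bibenzyl) bis-catechol (achiral) | Oc1cc2cc(c1O)Oc1ccc(cc1)CCc1ccc(O)c(O)c1Oc1ccccc1CC2 | target

**Step count**
Total steps: 7. Longest linear sequence: 5 steps (1 → 2 → 5 → 6 → 7, or 3 → 4 → 5 → 6 → 7).

**Steps most likely to fail, with fallbacks**

Step 6, the proposed macro-etherification, is the least certain. The aryl–palladium intermediate on ring D sits ortho to the ethano bridge, so it could instead arylate a C–H bond of ring A (giving a 9,10-dihydrophenanthrene), lose chlorine to hydrogen, or oligomerise. The fallback uses known chemistry, sets out from 11 and comes back at 12. Borylation of the aryl chloride with tetrahydroxydiboron (Pd(OAc)2, XPhos, KOAc, EtOH, 80 °C) gives (2-{2-[3-(4-{2-[2-hydroxy-3,4-dimethoxyphenyl]ethyl}phenoxy)-4,5-dimethoxyphenyl]ethyl}phenyl)boronic acid F1. An intramolecular Chan–Evans–Lam coupling (Cu(OAc)2, pyridine, 4 Å molecular sieves, CH2Cl2, air, rt, 2 mM) then closes the same ether oxidatively, without an aryl–palladium species, in a reaction class already used for macrocyclic diaryl ethers and 2,6-disubstituted phenols.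

Step 5 may lose selectivity: some arylation of the hindered ring C phenol, double arylation of 5, or slow turnover of the electron-rich ortho-methoxy aryl bromide. The fallback sets out from 10 and comes back at 11. Miyaura borylation at the C–Br bond only (Pd(dppf)Cl2, bis(pinacolato)diboron, KOAc, dioxane, 80 °C) gives 2-{5-[2-(2-chlorophenyl)ethyl]-2,3-dimethoxyphenyl}-4,4,5,5-tetramethyl-1,3,2-dioxaborolane F2. A Chan–Evans–Lam coupling of this boronate with 5 (Cu(OAc)2, pyridine, boric acid, MeCN, 4 Å molecular sieves, air, 70 °C) runs at lower temperature and is far more sensitive to steric hindrance at the phenol, so the ring B hydroxyl reacts and 11 results.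

Step 1 may stall because the phenoxide of 1 deactivates the aldehyde toward the ylide. The fallback avoids olefination, sets out from 1 and comes back at 5. Commercial 4-benzyloxybenzyl chloride and magnesium (THF, 0 °C) give (4-benzyloxybenzyl)magnesium chloride F3. Added in 2.5-fold amount to 1, the first equivalent deprotonates the phenol and the magnesium phenoxide then chelates and activates the aldehyde, giving racemic 2-(4-benzyloxyphenyl)-1-(2-hydroxy-3,4-dimethoxyphenyl)ethanol F4. Hydrogenolysis (H2, 10% Pd/C, EtOAc/AcOH, rt) removes the doubly activated benzylic hydroxyl and the O-benzyl group together, which erases the transient stereocentre and delivers 5.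

**Further compounds**
F1 | step 6 | (2-{2-[3-(4-{2-[2-hydroxy-3,4-dimethoxyphenyl]ethyl}phenoxy)-4,5-dimethoxyphenyl]ethyl}phenyl)boronic acid | COc1cc(CCc2ccccc2B(O)O)cc(Oc2ccc(CCc3ccc(OC)c(OC)c3O)cc2)c1OC
F2 | step 5 | 2-{5-[2-(2-chlorophenyl)ethyl]-2,3-dimethoxyphenyl}-4,4,5,5-tetramethyl-1,3,2-dioxaborolane | COc1cc(CCc2ccccc2Cl)cc(B2OC(C)(C)C(C)(C)O2)c1OC
F3 | step 1 | (4-benzyloxybenzyl)magnesium chloride | Cl[Mg]Cc1ccc(OCc2ccccc2)cc1
F4 | step 1 | 2-(4-benzyloxyphenyl)-1-(2-hydroxy-3,4-dimethoxyphenyl)ethanol (racemic) | COc1ccc(C(O)Cc2ccc(OCc3ccccc3)cc2)c(O)c1OC
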